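Target plus starting material stayed near the charge in the earlier runs: the last readings sum to 96.3 % in violet, 101 % in teal and 96.3 % in ochre, with 1 percentage point scatter on each reading. So I kept a ledger of two entries for each mole of starting material, the limiting reagent: turned into target, or left.

| setting | violet | teal | ochre | zeta | beta |
|---|---|---|---|---|---|
| starting material | 0.50 M | 0.50 M | 0.75 M | 0.50 M | 0.50 M |
| free catalyst | 7 mM | 11 mM | 5 mM | 5.0 mM | 5.0 mM |
| temperature | 29 °C | 37 °C | 29 °C | 40 °C | 25 °C |
| remark | run made earlier | run made earlier | run made earlier |  |  |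
| time |  |  |  | 1.5 h | 1.5 h |

| run | time / min | target / % | starting material / % |
|---|---|---|---|
| violet | 6.00 | 22.7 | 76.5 |
| violet | 10.0 | 35.9 | 64.4 |
| violet | 15.0 | 45.9 | 53.3 |
| violet | 25.0 | 61.8 | 35.9 |
| violet | 40.0 | 74.6 | 28.0 |
| violet | 60.0 | 81.1 | 15.7 |
| violet | 80.0 | 83.8 | 12.5 |
| teal | 3.00 | 32.3 | 68.2 |
| teal | 8.00 | 59.4 | 39.7 |
| teal | 15.0 | 78.9 | 20.3 |
| teal | 25.0 | 87.0 | 13.2 |
| teal | 30.0 | 90.1 | 11.2 |
| teal | 40.0 | 90.7 | 8.1 |
| teal | 50.0 | 94.0 | 7.0 |
| ochre | 6.00 | 16.4 | 82.5 |
| ochre | 15.0 | 35.8 | 64.9 |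
| ochre | 25.0 | 51.1 | 48.5 |
| ochre | 50.0 | 68.2 | 33.0 |
| ochre | 80.0 | 71.9 | 24.4 |

(standard deviation of a reading: 1 percentage point)

* which flask leads in amount of target, in percent of the starting material charged ("all alike" within 1.5 percentage points) (zeta / beta / all alike)
* how much target is there at the end, in percent of the starting material charged: zeta
* how much target is there at the end, in percent of the starting material charged: beta



To count turnovers from the second entry, I took logs. Violet's last reading gave 0.297 mM⁻¹: this is the turnover budget, ln(charged/left) per mM of free catalyst charged. Ochre, also at 29 °C but charged with 0.75 M of starting material against violet's 0.50 M, read 0.282 mM⁻¹. Teal, at 37 °C, read 0.242 mM⁻¹, lower than violet.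

I gave zeta teal's budget, since 37 °C stands next to 40 °C, and beta violet's, since 29 °C stands next to 25 °C. Then I closed each ledger at 5.0 mM of free catalyst:

zeta: budget × c(free catalyst) = 1.21, left 29.8 %, target 70.2 %

beta: budget × c(free catalyst) = 1.49, left 22.7 %, target 77.3 %

The forecast gave 70 % for zeta and 76 % for beta, and named beta the leader: “The cooler flask wins.”

The flasks gave 76.7 % in zeta and 76.2 % in beta, so the answer is all alike.

    starting material + free catalyst → free catalyst + target (k = 0.0768 L mol⁻¹ s⁻¹, Ea = 60.0 kJ mol⁻¹)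
    free catalyst → spent catalyst A (k = 6.59 × 10⁻⁵ s⁻¹, Ea = 93.0 kJ mol⁻¹)
    free catalyst + target → spent catalyst B (k = 3.90 × 10⁻⁴ L mol⁻¹ s⁻¹, Ea = 79.0 kJ mol⁻¹)
    (constants at 25 °C)

Zeta drew 0.296 mM⁻¹, more than teal's reading, and stopped with 0.457 % of its free catalyst; ten times the time changes nothing. The main reason for its shortfall is free catalyst with target turning into spent catalyst B: without that step zeta gives 93.4 %. Beta drew 0.290 mM⁻¹ by 1.50 h, close to violet's 0.297 mM⁻¹, yet kept 40.4 % of its free catalyst, and by 15.0 h it drew 0.427 mM⁻¹ and held 87.5 % target.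

(All runs come from a simulation for substances that don't exist.)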